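## The problem

The target joins two isopropyl-bearing six-membered carbocycles through an (E)-2-(hydroxymethyl)acrylate ester. Ring A is a cyclohexane whose two adjacent ring-fusion carbons carry, on the same face, the carbonyl carbon and the vinylic CH carbon of a seven-membered unsaturated lactone (ring B), which also holds the free carboxylic acid on its double bond. Beside the carbonyl-bearing fusion carbon lies a quaternary carbon with a tertiary hydroxyl (cis to the lactone carbonyl) and a CH2O arm acylated by the ring C acid. Beside the other fusion carbon lies the isopropyl carbon, trans to the vinylic arm. Ring C is a cyclohexene with CH2OH on the double bond and, on the two neighbouring sp3 carbons, the acrylate arm and an isopropyl group cis to each other.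

The four stereocentres of ring A are contiguous. If the ring is built around the quaternary carbinol, that centre can fix both fusion carbons, and its hydroxyl can then deliver hydrogen to set the isopropyl carbon. The two centres of ring C are remote from ring A and need their own control.

Several groups are fragile. The β-hydroxy lactone can undergo retro-aldol cleavage or dehydration. A free CH2OH on the quaternary carbon sits 1,4 to the lactone carbonyl and could translactonise to a five-membered lactone. The two 2-(oxymethyl)acrylates are open to conjugate addition and SN2′ displacement. Ring C has a doubly allylic methine. Three esters beside a free acid rule out hydrolytic deprotection at the end.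

The enabling feature is the pattern on ring A: a carboxyl carbon on one fusion carbon, a one-carbon arm on the next, cis, and a β-hydroxyl on the quaternary carbon. This is the retron of a cyclohex-3-enecarboxylic acid made by [3,3] ring contraction of a 6-alkenyl δ-lactone enolate, and its β-hydroxy ester is an acetate-aldol (Reformatsky) retron. Ring C has the skeleton of ring A less the lactone carbonyl carbon, with a double bond where ring A has the β-hydroxy acid. Loss of CO2 and water from a ring A intermediate therefore leads to ring C, with only the arm-bearing carbon needing the opposite configuration.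

## Retrosynthesis

**Late stage.** Target 39 is traced to its bis-silyl ether 38 and then to the tert-butyl ester 37. The free acid and the two primary allylic alcohols are thus released last, by non-hydrolytic reagents that spare the lactone and the acrylate ester. Cutting the acyl–oxygen bond of the side-chain ester in 37 gives ring A/B alcohol 24 and ring C acid 36. This is the only cut that splits the molecule into halves of similar size, and it asks only for selective acylation of a primary alcohol beside a tertiary one.

**Ring B.** The seven-membered lactone of 24 (through silyl ether 23) is opened at its C=C bond, not at the ester bond, giving diene 22. Lactonisation of a seco acid would need activation of a carboxyl that carries a cis β-hydroxyl (β-lactone risk) and an intermolecular synthesis of a hindered trisubstituted acrylate. Metathesis lets the ester be made by carboxylate alkylation and fixes the alkene geometry through the ring. Diene 22 comes from aldehyde 21, and 21 from PMB ether 19, which is the ester of acid 17 with commercial bromide 18.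

**Ring C acid.** Acid 36 is traced through 35 and 34 to (Z)-bromoenoate 33, made by Wittig olefination of cis aldehyde 30 with the ylide derived from 31. The bromoenoate allows the hydroxymethyl group to be put in by cross-coupling with retention, which avoids a β-alkoxy phosphonate. Aldehyde 30 is the α-epimer of trans aldehyde 28, which comes via alcohol 27 from cyclohexene 26. Cyclohexene 26 is the product of decarboxylative dehydration of the same acid 17 used for ring A (through β-lactone 25). This removes a separate ring C synthesis; the price is one epimerisation.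

**Isopropyl centre.** Acid 17 comes from cyclohexene acid 16 by hydrogenation directed by the homoallylic tertiary hydroxyl, the same topology as a 4-hydroxy-p-menth-1-ene. The forward step must deliver hydrogen only from the hydroxyl face.

**Key cut.** In 16 the bond between the two future fusion carbons is cut, which opens the carbocycle and leads back to δ-lactone 13. The alternative of cutting exocyclic bonds would leave the quaternary carbinol to be added to a preformed ring. Here it is in place first and relays its configuration to both new centres. The forward step is an Ireland–Claisen ring contraction of the lactone silyl ketene acetal.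

**Lactone.** Lactone 13 is opened at C3–C4 to bromoacetate 12 (an intramolecular Reformatsky retron), which is the ester of β-hydroxy ketone 10 with bromoacetyl bromide 11. The forward cyclisation must give the 4,6-trans hydroxy lactone.

**Aldol and enal.** Ketone 10 is cut at the carbinol carbon into enal 6 and silyloxyacetone 8 (from hydroxyacetone 7). The forward aldol must enolise 8 on the methyl side and select one face of 6. Enal 6 is the crossed aldol condensation product of isovaleraldehyde 1 (as its cyclohexylimine 3, from 1 and amine 2) and aldehyde 4.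

## Roads not taken

**Alternative 1:** The two exocyclic C–C bonds at the ring-fusion carbons would be made together by [2+2] addition of dichloroketene to the cyclohexenyl silyl ether A1, giving the cis-fused dichlorocyclobutanone A2.
- **Merits.** The isopropyl centre is in A1 from the start. Suprafacial addition guarantees the cis pair, and both ring substituents steer the ketene to the opposite face, which is the face the target needs. Alkoxide cleavage of A2 between C=O and CCl2 would release an ester and a masked aldehyde on neighbouring carbons. This reaches the fusion pattern in fewer steps than the seven needed here to reach 16.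
- **Weak points.** The two alkene carbons of A1 are both secondary allylic, so nothing strongly decides which one takes the carbonyl carbon. The quaternary carbinol is missing: the silyloxy carbon must become a ketone flanked by the ester-bearing fusion carbon (an enolisable, epimerisable β-keto ester) and then accept a hydroxymethyl nucleophile from one face.
- **Comparison.** The chosen plan is longer up to the ring but has the tertiary alcohol in place before ring closure. Its regiochemistry is fixed by intramolecularity, and the absolute configuration comes from one reagent-controlled aldol.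

**Alternative 2:** Ring B would be made last by oxygen insertion into the cis-octalone A3 to give lactone A4.
- **Merits.** The carbocyclic precursor already carries the ring B alkene, the ester and an acetonide-protected diol. If the insertion worked, the endgame would be shorter than the five operations this plan spends on ring B.
- **Weak points.** The oxygen must enter between the carbonyl and the allylic CH2, yet the ring-fusion methine on the other side is the more substituted and normally the better migrating group. The α-CH2 of A3 is doubly activated, so the double bond can move into conjugation and the fusion carbon α to the ketone can epimerise. An enzyme would need screening. A3 also contains all four ring A stereocentres, so the stereochemical problem is moved, not solved.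
- **Comparison.** In the chosen plan the position of the ester oxygen is unambiguous because the ester is made by carboxylate alkylation.

**Alternative 3:** Ring C would be built by Diels–Alder addition of diene A5 to the acryloyl oxazolidinone A6, giving cycloadduct A7.
- **Merits.** Endo addition with ortho/para regiochemistry sets the two ring C centres cis in one step, and the auxiliary gives the absolute configuration. For ring C this is stereochemically more secure than the present route, whose arm-bearing carbon rests on a kinetic protonation (step 17).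
- **Weak points.** The acyl group must be turned into isopropyl over several steps through an α-epimerisable ketone. Two protecting groups must be exchanged. The hard half (ring A with the quaternary carbinol and the cis-fused lactone) is not addressed at all.
- **Comparison.** The chosen plan takes ring C from intermediate 17 in eight steps and uses one stereocontrolled sequence for both halves. It must set against this the risk in step 17, for which a fallback is given.

Key step: step 7

Assumption: (+)-Ipc2BCl is taken to deliver methyl-ketone enol borinates to the Si face of aldehydes; compounds 4, 18 and 31 are bought.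

## Route

Step 1
Reactants: 1 isovaleraldehyde; 2 cyclohexylamine
Product: 3 N-cyclohexyl-3-methylbutan-1-imine
Conditions: MgSO4, Et2O, 0 °C to rt; distillation
Reagents that add atoms: none
Why: Condensation of an aldehyde with a primary amine gives the aldimine, which is needed for a directed crossed aldol in step 2.

Step 2
Reactants: 3 N-cyclohexyl-3-methylbutan-1-imine; 4 2-[(4-methoxybenzyl)oxy]acetaldehyde
Product: 6 (E)-2-isopropyl-4-[(4-methoxybenzyl)oxy]but-2-enal, via aldol 5 (not isolated)
Conditions: LiN(iPr)2, THF, −78 °C; 4, −78 °C; then aq. oxalic acid, THF, rt to 45 °C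
Reagents that add atoms: water, O
Why: Directed aldol condensation through the lithiated aldimine, which adds to the α-alkoxy aldehyde; acid hydrolysis and β-elimination give the conjugated enal, whose (E) geometry (formyl trans to CH2OPMB) is the thermodynamic one.

Step 3
Reactants: 7 hydroxyacetone
Product: 8 1-[(tert-butyldiphenylsilyl)oxy]propan-2-one
Conditions: TBDPSCl, imidazole, CH2Cl2, 0 °C to rt
Reagents that add atoms: tert-butyl(chloro)diphenylsilane, CC(C)(C)[Si](Cl)(c1ccccc1)c1ccccc1
Why: Silylation of a primary alcohol; the bulky silyl group is chosen because it resists 1,4-migration to a neighbouring alkoxide and survives the later acidic and basic steps.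

Step 4
Reactants: 8 1-[(tert-butyldiphenylsilyl)oxy]propan-2-one; 6 (E)-2-isopropyl-4-[(4-methoxybenzyl)oxy]but-2-enal
Product: 10 (4S,5E)-1-[(tert-butyldiphenylsilyl)oxy]-4-hydroxy-5-isopropyl-7-[(4-methoxybenzyl)oxy]hept-5-en-2-one, via enol borinate 9 (not isolated)
Conditions: (+)-Ipc2BCl, Et3N, Et2O, −78 to 0 °C; 6, −78 to −20 °C; then H2O2, pH 7 buffer, MeOH, 0 °C
Reagents that add atoms: none
Why: Ipc2BCl-mediated boron aldol of a methyl ketone: the hindered chloroborane/amine pair should enolise the methyl group, not the oxygenated methylene, and the (+)-reagent should deliver the enol borinate to the Si face of the enal, which sets the (S)-carbinol.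

Step 5
Reactants: 10 β-hydroxy ketone; 11 bromoacetyl bromide
Product: 12 (3S,4E)-7-[(tert-butyldiphenylsilyl)oxy]-4-isopropyl-1-[(4-methoxybenzyl)oxy]-6-oxohept-2-en-3-yl bromoacetate (numbered from the PMB end; configuration as in 10)
Conditions: pyridine, CH2Cl2, −20 °C
Reagents that add atoms: none
Why: Acylation of the secondary alcohol with an acid bromide under pyridine at low temperature, where β-hydroxy ketones do not eliminate.

Step 6
Reactants: 12 bromoacetate
Product: 13 (4R,6S)-4-{[(tert-butyldiphenylsilyl)oxy]methyl}-4-hydroxy-6-{(2E)-1-[(4-methoxybenzyl)oxy]-4-methylpent-2-en-3-yl}tetrahydro-2H-pyran-2-one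
Conditions: SmI2 (divalent samarium, 2.2 equiv), THF, −78 °C; then aq. NH4Cl
Reagents that add atoms: none
Why: Samarium Reformatsky cyclisation: the α-bromo ester is reduced to a trivalent samarium enolate that adds to the ketone through a chelated chair with the alkenyl and silyloxymethyl groups equatorial and the new hydroxyl axial, which gives the 4,6-trans hydroxy lactone by 1,3-induction.

Step 7
Reactants: 13 hydroxy lactone
Product: 16 (1S,2R,6R)-6-{[(tert-butyldiphenylsilyl)oxy]methyl}-6-hydroxy-3-isopropyl-2-{[(4-methoxybenzyl)oxy]methyl}cyclohex-3-ene-1-carboxylic acid, via bis-silyl ketene acetal 14 (not isolated), via trimethylsilyl ester 15 (not isolated)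
Conditions: LiN(iPr)2 (2.3 equiv), Me3SiCl/Et3N, THF, −78 °C to rt; toluene, 105 °C; then citric acid, MeOH/H2O, rt
Reagents that add atoms: none
Why: Double deprotonation with Me3SiCl present gives O-silyl ketene acetal 14 with the tertiary oxygen silylated (the transient alkoxide disfavours β-elimination), and on heating 14 undergoes an Ireland–Claisen [3,3] shift in which the bond between C3 and the alkene terminus forms as the ring C6–O bond breaks; the closest known reaction type is the ring contraction of 6-alkenyl δ-lactone silyl ketene acetals to cyclohex-3-enecarboxylic acids. The six-membered carbocycle (ring A) is closed by this bond formation itself, through a transition state shaped like a 2-oxabicyclo[2.2.2]octene; because the ketene acetal double bond is endocyclic, the six-atom array can only be a boat. The carboxyl-bearing carbon is set by the lactone: the alkene reaches the enolate carbon on the face where C6 holds it, and since the C4 hydroxyl is trans to the alkenyl group it ends cis to the carboxyl. The arm-bearing carbon is set by the (E) alkene: in the boat the CH2OPMB group points outward and ends cis to the carboxyl, while hydrogen takes the inside position. Chirality passes from C6, which becomes part of the new trisubstituted ring alkene. The step needs O-silylation over C-silylation and no β-elimination or retro-aldol; trapping in the flask at −78 °C and running the thermal stage on the neutral ketene acetal should secure this. Mild acidic methanolysis then cleaves the silyl ester and the tertiary trimethylsilyl ether to give 16.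

Step 8
Reactants: 16 cyclohexene acid
Product: 17 (1S,2S,3S,6R)-6-{[(tert-butyldiphenylsilyl)oxy]methyl}-6-hydroxy-3-isopropyl-2-{[(4-methoxybenzyl)oxy]methyl}cyclohexane-1-carboxylic acid
Conditions: H2 (1 atm), [Ir(cod)(PCy3)(py)]PF6 (5 mol%), CH2Cl2, 0 °C to rt
Reagents that add atoms: none
Why: Hydroxyl-directed homogeneous hydrogenation: the homoallylic tertiary hydroxyl (and the cis carboxyl) bind the cationic iridium, hydrogen is delivered to their face, and the isopropyl group ends trans to the PMB-oxymethyl arm; PMB and silyl ethers are inert.

Step 9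
Reactants: 17 cyclohexane acid; 18 tert-butyl 2-(bromomethyl)acrylate
Product: 19 2-(tert-butoxycarbonyl)allyl ester of 17
Conditions: Cs2CO3, DMF, 0 °C to rt
Reagents that add atoms: none
Why: O-Alkylation of the cesium carboxylate by an allylic bromide (SN2 and SN2′ give the same ester); the carboxyl is never activated, so the β-hydroxyl cannot close a β-lactone.

Step 10
Reactants: 19 PMB ether
Product: 21 aldehyde (formyl group in place of CH2OPMB; other centres as in 19), via alcohol 20 (not isolated)
Conditions: DDQ, CH2Cl2/pH 7 buffer, 0 °C; work-up; then Dess–Martin periodinane, NaHCO3, CH2Cl2, 0 °C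
Reagents that add atoms: none
Why: Oxidative PMB cleavage followed at once by Dess–Martin oxidation; the γ-hydroxy ester 20 is not stored because it could close to a γ-lactone.

Step 11
Reactants: 21 aldehyde
Product: 22 vinyl compound (CH=CH2 in place of CHO)
Conditions: CH2I2, Zn, Ti(OiPr)4, THF, 0 °C to rt
Reagents that add atoms: diiodomethane, ICI
Why: Takai methylenation is selective for aldehydes and is neither basic nor nucleophilic, so the 2-(acyloxymethyl)acrylate and the α-stereocentre should be left alone.

Step 12
Reactants: 22 diene
Product: 23 ring A/B lactone, tert-butyl ester, primary TBDPS ether (cis-fused; SMILES in the list)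
Conditions: [RuCl2(H2IMes)(=CH-C6H4-2-OiPr)] (second-generation Hoveyda–Grubbs catalyst, 10 mol%), toluene (2 mM), 80 °C
Reagents that add atoms: none
Why: Ring-closing metathesis of the vinyl group with the 1,1-disubstituted acrylate closes the seven-membered lactone as the trisubstituted enoate; the ring fixes CH2O cis to the ring carbon on the double bond.

Step 13
Reactants: 23 silyl ether
Product: 24 ring A/B diol (tertiary OH and free CH2OH), tert-butyl ester
Conditions: HF·pyridine, pyridine, THF, 0 °C to rt
Reagents that add atoms: none
Why: Fluoride cleavage of the primary silyl ether under buffered acidic conditions that leave the lactone, the tert-butyl ester and the tertiary alcohol untouched.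

Step 14
Reactants: 17 cyclohexane acid
Product: 26 trans cyclohexene of ring C (CH2OTBDPS on the double bond; isopropyl trans to CH2OPMB), via β-lactone 25 (not isolated)
Conditions: PhSO2Cl, pyridine, 0 °C; work-up; then toluene, 110 °C
Reagents that add atoms: none
Why: Carboxyl activation closes the cis β-hydroxy acid to the β-lactone with retention, and thermal cycloreversion expels CO2 to give the trisubstituted ring alkene; the two remaining stereocentres are not touched.

Step 15
Reactants: 26 PMB ether
Product: 27 trans alcohol (CH2OH in place of CH2OPMB)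
Conditions: DDQ, CH2Cl2/pH 7 buffer, 0 °C
Reagents that add atoms: none
Why: DDQ oxidises the PMB ether to a hemiacetal that hydrolyses to the alcohol; the allylic silyl ether is inert.

Step 16
Reactants: 27 trans alcohol
Product: 28 trans β,γ-unsaturated aldehyde
Conditions: Dess–Martin periodinane, NaHCO3, CH2Cl2, 0 °C
Reagents that add atoms: none
Why: Buffered Dess–Martin oxidation gives the aldehyde without base, so the ring double bond stays out of conjugation.

Step 17
Reactants: 28 trans aldehyde
Product: 30 cis aldehyde (formyl cis to isopropyl), via potassium dienolate 29 (not isolated)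
Conditions: KN(SiMe3)2, THF, −78 °C (28 added to the base); then AcOH, THF, −78 °C
Reagents that add atoms: none
Why: Kinetic α-protonation of the dienolate: 1,3-allylic strain with the exocyclic enolate should push the neighbouring isopropyl group pseudoaxial, the proton enters from the opposite face, and the less stable cis aldehyde forms with the ring alkene still unconjugated; this inverts the arm-bearing carbon to the ring C configuration.

Step 18
Reactants: 30 cis aldehyde; 31 methyl (triphenylphosphoranylidene)acetate
Product: 33 methyl (Z)-2-bromo-3-(ring C)acrylate, via bromo ylide 32 (not isolated)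
Conditions: 31, N-bromosuccinimide, CH2Cl2, −20 °C; then 30, 0 °C to rt
Reagents that add atoms: N-bromosuccinimide, O=C1CCC(=O)N1Br
Why: Wittig olefination with the α-bromo stabilised ylide made in the flask; the conditions are close to neutral, and stabilised ylides place the ester trans to the ring carbon, giving the (Z)-bromoenoate.

Step 19
Reactants: 33 bromoenoate
Product: 34 methyl (E)-2-(hydroxymethyl)-3-(ring C)acrylate
Conditions: Bu3SnCH2OH, Pd(PPh3)4 (zerovalent palladium, 10 mol%), 1,4-dioxane, 90 °C
Reagents that add atoms: (tributylstannyl)methanol, CCCC[Sn](CCCC)(CCCC)CO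
Why: Stille coupling transfers the hydroxymethyl group to the alkenyl bromide with retention of geometry, so CH2OH ends cis to the ring carbon.

Step 20
Reactants: 34 allylic alcohol
Product: 35 TBS ether of 34
Conditions: TBSCl, imidazole, DMF, 0 °C to rt
Reagents that add atoms: tert-butyl(chloro)dimethylsilane, CC(C)(C)[Si](C)(C)Cl
Why: Silylation of the primary allylic alcohol, so that the acid can be activated in step 22 without self-esterification.

Step 21
Reactants: 35 methyl ester
Product: 36 ring C acid, (E)-2-{[(tert-butyldimethylsilyl)oxy]methyl}-3-[(1R,6S)-3-{[(tert-butyldiphenylsilyl)oxy]methyl}-6-isopropylcyclohex-2-en-1-yl]acrylic acid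
Conditions: LiOH, THF/MeOH/H2O, rt; then 1 M HCl to pH 4
Reagents that add atoms: lithium hydroxide, [Li+].[OH-]
Why: Saponification of the methyl ester; both silyl ethers survive hydroxide at room temperature.

Step 22
Reactants: 36 ring C acid; 24 ring A/B diol
Product: 37 coupled ester (tert-butyl ester, TBS and TBDPS ethers)
Conditions: 36, 2,4,6-trichlorobenzoyl chloride, Et3N, THF, rt; then 24, DMAP, toluene, rt
Reagents that add atoms: none
Why: Yamaguchi esterification through the mixed anhydride: the primary alcohol reacts and the tertiary one does not; in the preferred chair of 24 the hydroxymethyl and the lactone carbonyl are trans-diaxial, which should slow translactonisation.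

Step 23
Reactants: 37 tert-butyl ester
Product: 38 free acid, bis-silyl ether
Conditions: Me3SiOTf, 2,6-lutidine, CH2Cl2, 0 °C; then citric acid, MeOH/H2O, 0 °C
Reagents that add atoms: none
Why: The silyl triflate converts the tert-butyl ester to the trimethylsilyl ester with loss of isobutene, without hydrolysis; brief acidic methanolysis frees the acid and any trimethylsilyl ether on the tertiary alcohol, while the lactone, the acrylate ester and the bulky silyl ethers remain.

Step 24
Reactants: 38 bis-silyl ether
Product: 39 target CNP0361406.6
Conditions: HF·pyridine, pyridine, THF, 0 °C to rt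
Reagents that add atoms: none
Why: Fluoride removes both silyl ethers; no base is present that could trigger retro-aldol cleavage or acyl migration.

## Compound list

1 | isovaleraldehyde | CC(C)CC=O | starting material
2 | cyclohexylamine | NC1CCCCC1 | starting material
3 | N-cyclohexyl-3-methylbutan-1-imine | CC(C)C/C=N/C1CCCCC1 | intermediate
4 | 2-[(4-methoxybenzyl)oxy]acetaldehyde | O=CCOCc1ccc(OC)cc1 | starting material
5 | 3-hydroxy-2-isopropyl-4-[(4-methoxybenzyl)oxy]butanal, mixture of diastereomers | CC(C)C(C=O)C(O)COCc1ccc(OC)cc1 | intermediate
6 | (E)-2-isopropyl-4-[(4-methoxybenzyl)oxy]but-2-enal | CC(C)/C(C=O)=C\COCc1ccc(OC)cc1 | intermediate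
7 | hydroxyacetone | CC(=O)CO | starting material
8 | 1-[(tert-butyldiphenylsilyl)oxy]propan-2-one | CC(=O)CO[Si](c1ccccc1)(c1ccccc1)C(C)(C)C | intermediate
9 | diisopinocampheyl enol borinate of 8 (methyl-side enolate) | C=C(CO[Si](c1ccccc1)(c1ccccc1)C(C)(C)C)OB([C@H]1C[C@H]2C[C@@H]([C@@H]1C)C2(C)C)[C@H]1C[C@H]2C[C@@H]([C@@H]1C)C2(C)C | intermediate
10 | (4S,5E)-1-[(tert-butyldiphenylsilyl)oxy]-4-hydroxy-5-isopropyl-7-[(4-methoxybenzyl)oxy]hept-5-en-2-one | CC(C)/C(=C\COCc1ccc(OC)cc1)[C@@H](O)CC(=O)CO[Si](c1ccccc1)(c1ccccc1)C(C)(C)C | intermediate
11 | bromoacetyl bromide | BrCC(Br)=O | starting material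
12 | bromoacetate of 10 | CC(C)/C(=C\COCc1ccc(OC)cc1)[C@@H](OC(=O)CBr)CC(=O)CO[Si](c1ccccc1)(c1ccccc1)C(C)(C)C | intermediate
13 | (4R,6S)-4-(TBDPS-oxymethyl)-4-hydroxy-6-[(E)-alkenyl] δ-lactone, hydroxyl trans to alkenyl | CC(C)/C(=C\COCc1ccc(OC)cc1)[C@@H]2C[C@](O)(CO[Si](c3ccccc3)(c4ccccc4)C(C)(C)C)CC(=O)O2 | intermediate
14 | bis(trimethylsilyl) ketene acetal of 13 | CC(C)/C(=C\COCc1ccc(OC)cc1)[C@@H]2C[C@](O[Si](C)(C)C)(CO[Si](c3ccccc3)(c4ccccc4)C(C)(C)C)C=C(O[Si](C)(C)C)O2 | intermediate
15 | trimethylsilyl ester and tertiary trimethylsilyl ether of 16 | CC(C)C1=CC[C@](O[Si](C)(C)C)(CO[Si](c2ccccc2)(c3ccccc3)C(C)(C)C)[C@@H](C(=O)O[Si](C)(C)C)[C@H]1COCc4ccc(OC)cc4 | intermediate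
16 | (1S,2R,6R) cyclohex-3-ene acid; carboxyl, hydroxyl and CH2OPMB all cis | CC(C)C1=CC[C@](O)(CO[Si](c2ccccc2)(c3ccccc3)C(C)(C)C)[C@@H](C(=O)O)[C@H]1COCc4ccc(OC)cc4 | intermediate
17 | (1S,2S,3S,6R) cyclohexane acid; isopropyl trans to CH2OPMB | CC(C)[C@@H]1CC[C@](O)(CO[Si](c2ccccc2)(c3ccccc3)C(C)(C)C)[C@@H](C(=O)O)[C@H]1COCc4ccc(OC)cc4 | intermediate
18 | tert-butyl 2-(bromomethyl)acrylate | C=C(CBr)C(=O)OC(C)(C)C | starting material
19 | 2-(tert-butoxycarbonyl)allyl ester of 17 | CC(C)[C@@H]1CC[C@](O)(CO[Si](c2ccccc2)(c3ccccc3)C(C)(C)C)[C@@H](C(=O)OCC(=C)C(=O)OC(C)(C)C)[C@H]1COCc4ccc(OC)cc4 | intermediate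
20 | primary alcohol from 19 | CC(C)[C@@H]1CC[C@](O)(CO[Si](c2ccccc2)(c3ccccc3)C(C)(C)C)[C@@H](C(=O)OCC(=C)C(=O)OC(C)(C)C)[C@H]1CO | intermediate
21 | aldehyde from 20 | CC(C)[C@@H]1CC[C@](O)(CO[Si](c2ccccc2)(c3ccccc3)C(C)(C)C)[C@@H](C(=O)OCC(=C)C(=O)OC(C)(C)C)[C@H]1C=O | intermediate
22 | vinyl compound (metathesis substrate) | CC(C)[C@@H]1CC[C@](O)(CO[Si](c2ccccc2)(c3ccccc3)C(C)(C)C)[C@@H](C(=O)OCC(=C)C(=O)OC(C)(C)C)[C@H]1C=C | intermediate
23 | ring A/B lactone, tert-butyl ester, TBDPS ether | CC(C)[C@@H]1CC[C@](O)(CO[Si](c3ccccc3)(c4ccccc4)C(C)(C)C)[C@H]2C(=O)OCC(C(=O)OC(C)(C)C)=C[C@@H]12 | intermediate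
24 | ring A/B lactone diol, tert-butyl ester | CC(C)[C@@H]1CC[C@](O)(CO)[C@H]2C(=O)OCC(C(=O)OC(C)(C)C)=C[C@@H]12 | intermediate
25 | cis-fused β-lactone of 17 | CC(C)[C@@H]1CC[C@@]2(CO[Si](c3ccccc3)(c4ccccc4)C(C)(C)C)OC(=O)[C@H]2[C@H]1COCc5ccc(OC)cc5 | intermediate
26 | trans ring C cyclohexene, PMB ether | CC(C)[C@@H]1CCC(CO[Si](c2ccccc2)(c3ccccc3)C(C)(C)C)=C[C@H]1COCc4ccc(OC)cc4 | intermediate
27 | trans ring C alcohol | CC(C)[C@@H]1CCC(CO[Si](c2ccccc2)(c3ccccc3)C(C)(C)C)=C[C@H]1CO | intermediate
28 | trans ring C aldehyde | CC(C)[C@@H]1CCC(CO[Si](c2ccccc2)(c3ccccc3)C(C)(C)C)=C[C@H]1C=O | intermediate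
29 | potassium dienolate of 28 | CC(C)[C@@H]1CCC(CO[Si](c2ccccc2)(c3ccccc3)C(C)(C)C)=CC1=C[O-].[K+] | intermediate
30 | cis ring C aldehyde, (1R,6S) | CC(C)[C@@H]1CCC(CO[Si](c2ccccc2)(c3ccccc3)C(C)(C)C)=C[C@@H]1C=O | intermediate
31 | methyl (triphenylphosphoranylidene)acetate | COC(=O)C=P(c1ccccc1)(c1ccccc1)c1ccccc1 | starting material
32 | methyl bromo(triphenylphosphoranylidene)acetate | COC(=O)C(Br)=P(c1ccccc1)(c1ccccc1)c1ccccc1 | intermediate
33 | methyl (Z)-2-bromoacrylate on ring C | CC(C)[C@@H]1CCC(CO[Si](c2ccccc2)(c3ccccc3)C(C)(C)C)=C[C@@H]1/C=C(\Br)C(=O)OC | intermediate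
34 | methyl (E)-2-(hydroxymethyl)acrylate on ring C | CC(C)[C@@H]1CCC(CO[Si](c2ccccc2)(c3ccccc3)C(C)(C)C)=C[C@@H]1/C=C(\CO)C(=O)OC | intermediate
35 | TBS ether of 34 | CC(C)[C@@H]1CCC(CO[Si](c2ccccc2)(c3ccccc3)C(C)(C)C)=C[C@@H]1/C=C(\CO[Si](C)(C)C(C)(C)C)C(=O)OC | intermediate
36 | ring C acid | CC(C)[C@@H]1CCC(CO[Si](c2ccccc2)(c3ccccc3)C(C)(C)C)=C[C@@H]1/C=C(\CO[Si](C)(C)C(C)(C)C)C(=O)O | intermediate
37 | coupled ester, fully protected | CC(C)[C@@H]1CC[C@](O)(COC(=O)/C(=C/[C@H]2C=C(CO[Si](c3ccccc3)(c3ccccc3)C(C)(C)C)CC[C@H]2C(C)C)CO[Si](C)(C)C(C)(C)C)[C@H]2C(=O)OCC(C(=O)OC(C)(C)C)=C[C@@H]12 | intermediate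
38 | free acid, bis-silyl ether | CC(C)[C@@H]1CC[C@](O)(COC(=O)/C(=C/[C@H]2C=C(CO[Si](c3ccccc3)(c3ccccc3)C(C)(C)C)CC[C@H]2C(C)C)CO[Si](C)(C)C(C)(C)C)[C@H]2C(=O)OCC(C(=O)O)=C[C@@H]12 | intermediate
39 | CNP0361406.6 | CC(C)[C@@H]1CC[C@](O)(COC(=O)/C(=C/[C@H]2C=C(CO)CC[C@H]2C(C)C)CO)[C@H]2C(=O)OCC(C(=O)O)=C[C@@H]12 | target

## Step count and risks

Total: 24 steps. Longest linear sequence: 18 steps (1, 2, 4–8, 14–24). The ring A/B line (1, 2, 4–13, 22–24) has 15.

**Step 7 (key step).** Enolisation of a β-oxygenated lactone may lead to β-elimination or retro-aldol ring opening before silylation. Silylation may go partly to carbon. The enforced boat, with the silyloxymethyl group on the alkene side, may need more forcing than the ketene acetal tolerates. Fallback: the route leaves 13, whose tertiary alcohol is capped with Et3SiOTf and 2,6-lutidine to give triethylsilyl ether F1, so that no alkoxide is present. Enolisation and silylation as before give ketene acetal F2, which rearranges on heating to trimethylsilyl ester F3. Mild methanolysis gives the triethylsilyl-protected acid F4. Aqueous acetic acid in THF removes the triethylsilyl group, and the route is rejoined at 16.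

**Step 17.** Facial selectivity in the protonation may be poor, because an aldehyde enolate has hydrogen on the exocyclic carbon and the allylic strain that tilts the isopropyl group is weaker than in ketone or ester enolates. Self-aldol during enolisation and return to the trans isomer are further risks. Fallback: from 28, chlorite oxidation gives trans acid F5 and Me3SiCHN2 gives trans methyl ester F6. The ester enolate has two non-hydrogen groups on the exocyclic carbon, which should enforce the pseudoaxial isopropyl. Deprotonation with LiN(iPr)2 in THF/HMPA at −78 °C and quenching with acetic acid should give cis ester F7. Reduction with iBu2AlH at −78 °C returns to 30.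

**Step 4.** Enolisation may occur partly on the oxygenated side, and reagent control with an α-branched enal may give incomplete enantioselectivity.

**Step 10 (and step 11).** The γ-hydroxy ester 20 may lactonise with loss of the acrylate alcohol before it is oxidised. The 2-(acyloxymethyl)acrylate may be attacked during methylenation. Fallback: from 17, N,N′-diisopropyl-O-tert-butylisourea gives tert-butyl ester F8, which is too hindered to lactonise. DDQ gives alcohol F9 and Dess–Martin oxidation gives aldehyde F10. Ph3P=CH2 (now safe, since no acrylate is present) gives vinyl ester F11. Me3SiOTf with 2,6-lutidine frees vinyl acid F12. Alkylation with 18 and Cs2CO3 rejoins the route at 22.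

**Step 22.** The neopentyl-type primary alcohol acylates slowly, and under basic acylation conditions the free CH2OH may attack the ring B lactone (translactonisation to the five-membered lactone). Fallback: from 24, cyclodehydration of the 1,2-diol with PPh3 and diisopropyl azodicarboxylate gives spiro-epoxide F13. Acid 36 then opens it at the CH2 carbon (catalytic Bu4NBr, MeCN, 60 °C), which forms the ester and the tertiary alcohol in one event and rejoins the route at 37.

## Further compounds

F1 | step 7 | tertiary triethylsilyl ether of lactone 13 | CC(C)/C(=C\COCc1ccc(OC)cc1)[C@@H]2C[C@](O[Si](CC)(CC)CC)(CO[Si](c3ccccc3)(c4ccccc4)C(C)(C)C)CC(=O)O2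
F2 | step 7 | trimethylsilyl ketene acetal of F1 | CC(C)/C(=C\COCc1ccc(OC)cc1)[C@@H]2C[C@](O[Si](CC)(CC)CC)(CO[Si](c3ccccc3)(c4ccccc4)C(C)(C)C)C=C(O[Si](C)(C)C)O2
F3 | step 7 | trimethylsilyl ester of F4 | CC(C)C1=CC[C@](O[Si](CC)(CC)CC)(CO[Si](c2ccccc2)(c3ccccc3)C(C)(C)C)[C@@H](C(=O)O[Si](C)(C)C)[C@H]1COCc4ccc(OC)cc4
F4 | step 7 | triethylsilyl-protected cyclohexene acid | CC(C)C1=CC[C@](O[Si](CC)(CC)CC)(CO[Si](c2ccccc2)(c3ccccc3)C(C)(C)C)[C@@H](C(=O)O)[C@H]1COCc4ccc(OC)cc4
F5 | step 17 | trans ring C carboxylic acid | CC(C)[C@@H]1CCC(CO[Si](c2ccccc2)(c3ccccc3)C(C)(C)C)=C[C@H]1C(=O)O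
F6 | step 17 | trans ring C methyl ester | CC(C)[C@@H]1CCC(CO[Si](c2ccccc2)(c3ccccc3)C(C)(C)C)=C[C@H]1C(=O)OC
F7 | step 17 | cis ring C methyl ester | CC(C)[C@@H]1CCC(CO[Si](c2ccccc2)(c3ccccc3)C(C)(C)C)=C[C@@H]1C(=O)OC
F8 | step 10 | tert-butyl ester of 17 | CC(C)[C@@H]1CC[C@](O)(CO[Si](c2ccccc2)(c3ccccc3)C(C)(C)C)[C@@H](C(=O)OC(C)(C)C)[C@H]1COCc4ccc(OC)cc4
F9 | step 10 | primary alcohol, tert-butyl ester | CC(C)[C@@H]1CC[C@](O)(CO[Si](c2ccccc2)(c3ccccc3)C(C)(C)C)[C@@H](C(=O)OC(C)(C)C)[C@H]1CO
F10 | step 10 | aldehyde, tert-butyl ester | CC(C)[C@@H]1CC[C@](O)(CO[Si](c2ccccc2)(c3ccccc3)C(C)(C)C)[C@@H](C(=O)OC(C)(C)C)[C@H]1C=O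
F11 | step 10 | vinyl compound, tert-butyl ester | CC(C)[C@@H]1CC[C@](O)(CO[Si](c2ccccc2)(c3ccccc3)C(C)(C)C)[C@@H](C(=O)OC(C)(C)C)[C@H]1C=C
F12 | step 10 | vinyl acid | CC(C)[C@@H]1CC[C@](O)(CO[Si](c2ccccc2)(c3ccccc3)C(C)(C)C)[C@@H](C(=O)O)[C@H]1C=C
F13 | step 22 | spiro-epoxide of the ring A/B lactone | CC(C)[C@@H]1CC[C@]3(CO3)[C@H]2C(=O)OCC(C(=O)OC(C)(C)C)=C[C@@H]12
A1 | alternative 1 | tert-butyldimethylsilyl ether of cis-4-isopropylcyclohex-2-en-1-ol | CC(C)[C@@H]1CC[C@H](O[Si](C)(C)C(C)(C)C)C=C1
A2 | alternative 1 | cis-fused dichlorocyclobutanone on ring A | CC(C)[C@@H]1CC[C@H](O[Si](C)(C)C(C)(C)C)[C@H]2C(=O)C(Cl)(Cl)[C@@H]12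
A3 | alternative 2 | cis-fused octalone with acetonide and tert-butyl ester | CC(C)[C@@H]1CC[C@]3(COC(C)(C)O3)[C@H]2C(=O)CC(C(=O)OC(C)(C)C)=C[C@@H]12
A4 | alternative 2 | ring A/ring B lactone with acetonide-protected diol | CC(C)[C@@H]1CC[C@]3(COC(C)(C)O3)[C@H]2C(=O)OCC(C(=O)OC(C)(C)C)=C[C@@H]12
A5 | alternative 3 | (E)-1-(TBS-oxymethyl)-3-(PMB-oxymethyl)buta-1,3-diene | C=C(COCc1ccc(OC)cc1)/C=C/CO[Si](C)(C)C(C)(C)C
A6 | alternative 3 | (S)-3-acryloyl-4-benzyloxazolidin-2-one | C=CC(=O)N1C(=O)OC[C@@H]1Cc1ccccc1
A7 | alternative 3 | cis ring C cycloadduct | CC(C)(C)[Si](C)(C)OC[C@H]1C=C(COCc2ccc(OC)cc2)CC[C@H]1C(=O)N3C(=O)OC[C@@H]3Cc4ccccc4
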